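**Retrosynthetic overview** (halimane numbering: ring A = C1–C5 and C10, ring B = C5–C10; C9 carries the C20 methyl and the C11–C16 chain, C8 carries C17)
1. Late stage: the C15–O ester bond (acid plus 1,3-O-benzylidene-glycerol), the C20 methyl from a C9–CO2Me group, and C6–C7 from C6=C7.
2. Key disconnection: bonds C5–C10 and C8–C9 together, by an intramolecular Diels–Alder reaction of an acyclic allenoate (diene C5=C6–C7=C8 with 5E,7Z geometry, dienophile C9=C10, tether C1–C4); rings A and B form together in this one step and no other ring-forming step is needed.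
3. Enabling feature: ring B is a six-membered carbocycle whose C10 bears the C1=C10 double bond (endocyclic to ring A, exocyclic to ring B) directly beside quaternary C9, so C1=C10–C9 is the footprint of an allene C1=C10=C9 that has reacted through its C9=C10 bond; the C9 methyl is read as a spent ester activator.
4. Stereochemistry: an (S)-propargylic mesylate gives the (Ra)-allene by anti carbonylation and the axis sets C9; endo addition plus the 5E/7Z diene geometry sets C5 and C8; C13 comes from (R)-citronellol.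
5. Precursor assembly: an ynone from a C1–C8 dienyl Weinreb amide (Takai olefination and Suzuki–Miyaura coupling on methyl 4,4-dimethyl-5-oxopentanoate) and a C9–C16 alkyne (citronellol, ozonolysis, Ohira–Bestmann).

Key step: step 11

Remark: methyl 4,4-dimethyl-5-oxopentanoate (the conjugate adduct of isobutyraldehyde and methyl acrylate) is taken as a purchasable building block; TBS = tert-butyldimethylsilyl.

**Step 1**
Reactants: 1 methyl 4,4-dimethyl-5-oxopentanoate
Product: 2 methyl (5E)-6-iodo-4,4-dimethylhex-5-enoate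
Conditions: CrCl2 (6 equiv), CHI3 (2 equiv), THF, 0 °C → rt
Reagents that add atoms: iodoform IC(I)I
Why: Takai olefination, in which the geminal dichromium reagent adds to the hindered aldehyde and eliminates to the (E)-iodoalkene, while the methyl ester is inert to the organochromium species.

**Step 2**
Reactants: 2 methyl (5E)-6-iodo-4,4-dimethylhex-5-enoate; 3 (Z)-prop-1-en-1-ylboronic acid
Product: 4 methyl (5E,7Z)-4,4-dimethylnona-5,7-dienoate
Conditions: Pd(PPh3)4 (5 mol %), K3PO4, THF/H2O, 40 °C
Reagents that add atoms: none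
Why: Suzuki–Miyaura coupling proceeds with retention of geometry at both alkenyl partners, so the E iodide and the Z boronic acid should give the 5E,7Z diene.

**Step 3**
Reactants: 4 methyl (5E,7Z)-4,4-dimethylnona-5,7-dienoate
Product: 5 (5E,7Z)-N-methoxy-N,4,4-trimethylnona-5,7-dienamide
Conditions: MeNH(OMe)·HCl, iPrMgCl, THF, −20 → 0 °C
Reagents that add atoms: N,O-dimethylhydroxylamine hydrochloride CNOC.Cl
Why: Weinreb amide formation by aminolysis of the ester with the chloromagnesium amide, which leaves the diene untouched.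

**Step 4**
Reactants: 6 (R)-citronellol
Product: 7 tert-butyl{[(3R)-3,7-dimethyloct-6-en-1-yl]oxy}dimethylsilane
Conditions: TBSCl, imidazole, DMF, rt
Reagents that add atoms: tert-butyldimethylsilyl chloride CC(C)(C)[Si](C)(C)Cl
Why: Standard silylation of a primary alcohol; the ether masks the future C15 through the organometallic and hydride steps.

**Step 5**
Reactants: 7 tert-butyl{[(3R)-3,7-dimethyloct-6-en-1-yl]oxy}dimethylsilane
Product: 9 (4R)-6-[(tert-butyldimethylsilyl)oxy]-4-methylhexanal, via ozonide 8 (not isolated)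
Conditions: O3, CH2Cl2, −78 °C; then PPh3, −78 °C → rt
Reagents that add atoms: ozone [O-][O+]=O
Why: Ozonolysis with reductive work-up cleaves the trisubstituted alkene to the aldehyde without touching the remote stereocentre (the future C13).

**Step 6**
Reactants: 9 (4R)-6-[(tert-butyldimethylsilyl)oxy]-4-methylhexanal
Product: 10 tert-butyldimethyl{[(3R)-3-methylhept-6-yn-1-yl]oxy}silane
Conditions: dimethyl (1-diazo-2-oxopropyl)phosphonate, K2CO3, MeOH, 0 °C → rt
Reagents that add atoms: dimethyl (1-diazo-2-oxopropyl)phosphonate COP(=O)(OC)C(=[N+]=[N-])C(C)=O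
Why: Ohira–Bestmann (Seyferth–Gilbert) homologation converts the aldehyde into the terminal alkyne under mild base that does not affect the silyl ether.

**Step 7**
Reactants: 10 tert-butyldimethyl{[(3R)-3-methylhept-6-yn-1-yl]oxy}silane; 5 (5E,7Z)-N-methoxy-N,4,4-trimethylnona-5,7-dienamide
Product: 12 (3R,12E,14Z)-1-[(tert-butyldimethylsilyl)oxy]-3,11,11-trimethylhexadeca-12,14-dien-6-yn-8-one, via lithium acetylide 11 (not isolated)
Conditions: n-BuLi, THF, −78 °C; then 5, −78 → 0 °C; aq. NH4Cl
Reagents that add atoms: none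
Why: Acylation of a lithium acetylide by a Weinreb amide, whose stable chelated tetrahedral intermediate prevents over-addition and releases the ynone on work-up.

**Step 8**
Reactants: 12 (3R,12E,14Z)-1-[(tert-butyldimethylsilyl)oxy]-3,11,11-trimethylhexadeca-12,14-dien-6-yn-8-one
Product: 13 (3R,8S,12E,14Z)-1-[(tert-butyldimethylsilyl)oxy]-3,11,11-trimethylhexadeca-12,14-dien-6-yn-8-ol
Conditions: RuCl[(S,S)-TsDPEN](p-cymene) (2 mol %), KOH (2.5 mol %), iPrOH, rt
Reagents that add atoms: none
Why: Noyori asymmetric transfer hydrogenation of an alkynyl ketone, in which the alkyne is the π group recognised by the catalyst, so the (S,S) ligand should deliver the (S)-carbinol without reducing the alkyne or the diene.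

**Step 9**
Reactants: 13 (3R,8S,12E,14Z)-1-[(tert-butyldimethylsilyl)oxy]-3,11,11-trimethylhexadeca-12,14-dien-6-yn-8-ol
Product: 14 (3R,8S,12E,14Z)-1-[(tert-butyldimethylsilyl)oxy]-3,11,11-trimethylhexadeca-12,14-dien-6-yn-8-yl methanesulfonate
Conditions: MsCl, Et3N, CH2Cl2, −40 → 0 °C (used crude)
Reagents that add atoms: methanesulfonyl chloride CS(=O)(=O)Cl
Why: O-Sulfonylation with retention at carbon turns the carbinol into a leaving group for the 1,3-substitution.

**Step 10**
Reactants: 14 (3R,8S,12E,14Z)-1-[(tert-butyldimethylsilyl)oxy]-3,11,11-trimethylhexadeca-12,14-dien-6-yn-8-yl methanesulfonate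
Product: 15 methyl (Ra,8E,10Z)-2-[(3R)-5-[(tert-butyldimethylsilyl)oxy]-3-methylpentyl]-7,7-dimethyldodeca-2,3,8,10-tetraenoate
Conditions: Pd(PPh3)4 (5 mol %), CO (1 atm), MeOH, 2,6-lutidine, THF, rt
Reagents that add atoms: carbon monoxide [C-]#[O+]; methanol CO
Why: Palladium-catalysed methoxycarbonylation of a propargylic mesylate: zerovalent palladium adds anti in an SN2′ sense to give an allenylpalladium species, and CO insertion and methanolysis with retention give net anti 1,3-substitution, so the (S) carbinol centre is transcribed into the (Ra) allene axis.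

**Step 11**
Reactants: 15 methyl (Ra,8E,10Z)-2-[(3R)-5-[(tert-butyldimethylsilyl)oxy]-3-methylpentyl]-7,7-dimethyldodeca-2,3,8,10-tetraenoate
Product: 16 methyl (1S,2R,4aS)-1-[(3R)-5-[(tert-butyldimethylsilyl)oxy]-3-methylpentyl]-2,5,5-trimethyl-1,2,4a,5,6,7-hexahydronaphthalene-1-carboxylate (halimane numbering: C1=C10 and C6=C7 alkenes; CO2Me on C9 in the place of the C20 methyl; C5, C8 and C9 arranged as in the target)
Conditions: Me2AlCl (2 equiv), CH2Cl2, −78 → −20 °C
Reagents that add atoms: none
Why: Me2AlCl binds the ester carbonyl and the ester-conjugated C9=C10 π bond of the allene adds suprafacially to the s-cis C5=C6–C7=C8 diene in a concerted but asynchronous [4+2] process in which C5–C10 bonding (to the electrophilic central allene carbon) runs ahead of C8–C9 bonding. The closest known reaction type is the Lewis-acid-promoted intramolecular Diels–Alder reaction of allenic esters and other allenic dienophiles tethered through the remote allene terminus, together with aluminium-promoted cyclisations of 1,7,9-decatrienoates. Ring A (C10, C1, C2, C3, C4, C5) closes through the C5–C10 bond as the six-membered tether ring of a type 1 intramolecular Diels–Alder reaction and keeps the second allene π bond as the endocyclic C1=C10 alkene, while ring B (C5–C10) is the new cyclohexene closed by both bonds. C9 is fixed by the allene axis, because tether carbon C2 lies in the plane of the C9=C10 π lobes and lets the diene reach only the face syn to C2, so that CO2Me and C11 keep defined places on the new quaternary centre; C5 and C8 follow from the endo rule (aluminium-bound CO2Me under C6–C7) combined with the diene geometry, the outside C4 of the 5E alkene ending cis to CO2Me and the inside methyl of the 7Z alkene ending trans to CO2Me and cis to C11. The step needs endo over exo selectivity, reaction at C9=C10 and not at the tether-proximal C1=C10 bond, and no Z to E leakage; the Lewis-acid-lowered LUMO localised on C9=C10, the gem-dimethyl tether and the low temperature should secure these.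

**Step 12**
Reactants: 16 (Diels–Alder adduct, as above)
Product: 17 methyl (1S,2R,4aS)-1-[(3R)-5-[(tert-butyldimethylsilyl)oxy]-3-methylpentyl]-2,5,5-trimethyl-1,2,3,4,4a,5,6,7-octahydronaphthalene-1-carboxylate
Conditions: H2 (4 atm), RhCl(PPh3)3 (10 mol %), benzene/EtOH, rt
Reagents that add atoms: none
Why: Chemoselective homogeneous hydrogenation: RhCl(PPh3)3 should reduce the cis-disubstituted C6=C7 alkene far faster than the trisubstituted C1=C10 alkene, which is shielded by quaternary C9 and by C5.

**Step 13**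
Reactants: 17 (saturated ester, as above)
Product: 18 [(1S,2R,4aS)-1-[(3R)-5-[(tert-butyldimethylsilyl)oxy]-3-methylpentyl]-2,5,5-trimethyl-1,2,3,4,4a,5,6,7-octahydronaphthalen-1-yl]methanol
Conditions: LiAlH4, THF, 0 °C → reflux
Reagents that add atoms: none
Why: Hydride reduction of the hindered neopentyl-type ester to the primary alcohol; the silyl ether and the isolated alkene are inert.

**Step 14**
Reactants: 18 (C20 carbinol, as above)
Product: 19 (1S,2R,4aS)-1-[(3R)-5-[(tert-butyldimethylsilyl)oxy]-3-methylpentyl]-2,5,5-trimethyl-1,2,3,4,4a,5,6,7-octahydronaphthalene-1-carbaldehyde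
Conditions: Dess–Martin periodinane, NaHCO3, CH2Cl2, rt
Reagents that add atoms: none
Why: Dess–Martin oxidation gives the non-enolisable aldehyde under buffered conditions that spare the silyl ether.

**Step 15**
Reactants: 19 (C20 aldehyde, as above)
Product: 21 (3R)-3-methyl-5-[(1R,2R,4aS)-1,2,5,5-tetramethyl-1,2,3,4,4a,5,6,7-octahydronaphthalen-1-yl]pentan-1-ol, via hydrazone 20 (not isolated)
Conditions: N2H4·H2O, diethylene glycol, 130 °C; then KOH, 200 °C
Reagents that add atoms: none
Why: Wolff–Kishner reduction (Huang–Minlon procedure) turns the formyl group into the C20 methyl without epimerisation because C9 is quaternary, and the hot KOH should also cleave the primary silyl ether to free the C15 alcohol.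

**Step 16**
Reactants: 21 (C15 alcohol, as above)
Product: 23 (3R)-3-methyl-5-[(1R,2R,4aS)-1,2,5,5-tetramethyl-1,2,3,4,4a,5,6,7-octahydronaphthalen-1-yl]pentanoic acid, via aldehyde 22 (not isolated)
Conditions: TEMPO (20 mol %), PhI(OAc)2 (2.5 equiv), MeCN/H2O (1:1), rt
Reagents that add atoms: water O
Why: Oxoammonium (TEMPO) oxidation of the primary alcohol through the aldehyde hydrate to the acid, under conditions that tolerate the trisubstituted alkene.

**Step 17**
Reactants: 23 (acid, as above); 24 cis-2-phenyl-1,3-dioxan-5-ol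
Product: 25 cis-2-phenyl-1,3-dioxan-5-yl (3R)-3-methyl-5-[(1R,2R,4aS)-1,2,5,5-tetramethyl-1,2,3,4,4a,5,6,7-octahydronaphthalen-1-yl]pentanoate
Conditions: EDC·HCl, DMAP, CH2Cl2, 0 °C → rt
Reagents that add atoms: none
Why: Steglich esterification places the acyl group on the secondary (C2) oxygen of glycerol, whose primary hydroxyls are blocked as the benzylidene acetal.

**Step 18**
Reactants: 25 (benzylidene-protected ester, as above)
Product: 27 1,3-dihydroxypropan-2-yl (3R)-3-methyl-5-[(1R,2R,4aS)-1,2,5,5-tetramethyl-1,2,3,4,4a,5,6,7-octahydronaphthalen-1-yl]pentanoate (target), via cyclic borate 26 (not isolated)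
Conditions: B(OH)3, B(OMe)3, 100 °C; then H2O, 0 °C
Reagents that add atoms: none
Why: Borate-mediated transacetalisation removes the benzylidene group under neutral, non-nucleophilic conditions, and cold hydrolysis of the 1,3-borate should release the diol with the acyl group still on the secondary oxygen.

**Compound list**
1 | methyl 4,4-dimethyl-5-oxopentanoate | COC(=O)CCC(C)(C)C=O | starting material
2 | methyl (5E)-6-iodo-4,4-dimethylhex-5-enoate | COC(=O)CCC(C)(C)/C=C/I | intermediate
3 | (Z)-prop-1-en-1-ylboronic acid | C/C=C\B(O)O | starting material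
4 | methyl (5E,7Z)-4,4-dimethylnona-5,7-dienoate | COC(=O)CCC(C)(C)/C=C/C=C\C | intermediate
5 | (5E,7Z)-N-methoxy-N,4,4-trimethylnona-5,7-dienamide | CON(C)C(=O)CCC(C)(C)/C=C/C=C\C | intermediate
6 | (R)-citronellol, (3R)-3,7-dimethyloct-6-en-1-ol | C[C@H](CCC=C(C)C)CCO | starting material
7 | tert-butyl{[(3R)-3,7-dimethyloct-6-en-1-yl]oxy}dimethylsilane | C[C@H](CCC=C(C)C)CCO[Si](C)(C)C(C)(C)C | intermediate
8 | ozonide of 7, 3-[(3R)-5-(TBS-oxy)-3-methylpentyl]-5,5-dimethyl-1,2,4-trioxolane | C[C@H](CCC1OOC(C)(C)O1)CCO[Si](C)(C)C(C)(C)C | intermediate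
9 | (4R)-6-[(tert-butyldimethylsilyl)oxy]-4-methylhexanal | C[C@H](CCC=O)CCO[Si](C)(C)C(C)(C)C | intermediate
10 | tert-butyldimethyl{[(3R)-3-methylhept-6-yn-1-yl]oxy}silane | C[C@H](CCC#C)CCO[Si](C)(C)C(C)(C)C | intermediate
11 | lithium acetylide of 10 | C[C@H](CCC#C[Li])CCO[Si](C)(C)C(C)(C)C | intermediate
12 | (3R,12E,14Z)-1-[(tert-butyldimethylsilyl)oxy]-3,11,11-trimethylhexadeca-12,14-dien-6-yn-8-one | C[C@H](CCC#CC(=O)CCC(C)(C)/C=C/C=C\C)CCO[Si](C)(C)C(C)(C)C | intermediate
13 | (3R,8S,12E,14Z)-1-[(tert-butyldimethylsilyl)oxy]-3,11,11-trimethylhexadeca-12,14-dien-6-yn-8-ol | C[C@H](CCC#C[C@@H](O)CCC(C)(C)/C=C/C=C\C)CCO[Si](C)(C)C(C)(C)C | intermediate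
14 | (3R,8S,12E,14Z)-1-[(tert-butyldimethylsilyl)oxy]-3,11,11-trimethylhexadeca-12,14-dien-6-yn-8-yl methanesulfonate | C[C@H](CCC#C[C@@H](OS(C)(=O)=O)CCC(C)(C)/C=C/C=C\C)CCO[Si](C)(C)C(C)(C)C | intermediate
15 | methyl (Ra,8E,10Z)-2-[(3R)-5-[(tert-butyldimethylsilyl)oxy]-3-methylpentyl]-7,7-dimethyldodeca-2,3,8,10-tetraenoate | COC(=O)C(CC[C@@H](C)CCO[Si](C)(C)C(C)(C)C)=[C@]=C([H])CCC(C)(C)/C=C/C=C\C | intermediate
16 | methyl (1S,2R,4aS)-1-[(3R)-5-[(tert-butyldimethylsilyl)oxy]-3-methylpentyl]-2,5,5-trimethyl-1,2,4a,5,6,7-hexahydronaphthalene-1-carboxylate | C[C@H](CC[C@@]1(C(=O)OC)C2=CCCC(C)(C)[C@@H]2C=C[C@H]1C)CCO[Si](C)(C)C(C)(C)C | intermediate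
17 | methyl (1S,2R,4aS)-1-[(3R)-5-[(tert-butyldimethylsilyl)oxy]-3-methylpentyl]-2,5,5-trimethyl-1,2,3,4,4a,5,6,7-octahydronaphthalene-1-carboxylate | C[C@H](CC[C@@]1(C(=O)OC)C2=CCCC(C)(C)[C@@H]2CC[C@H]1C)CCO[Si](C)(C)C(C)(C)C | intermediate
18 | [(1S,2R,4aS)-1-[(3R)-5-[(tert-butyldimethylsilyl)oxy]-3-methylpentyl]-2,5,5-trimethyl-1,2,3,4,4a,5,6,7-octahydronaphthalen-1-yl]methanol | C[C@H](CC[C@@]1(CO)C2=CCCC(C)(C)[C@@H]2CC[C@H]1C)CCO[Si](C)(C)C(C)(C)C | intermediate
19 | (1S,2R,4aS)-1-[(3R)-5-[(tert-butyldimethylsilyl)oxy]-3-methylpentyl]-2,5,5-trimethyl-1,2,3,4,4a,5,6,7-octahydronaphthalene-1-carbaldehyde | C[C@H](CC[C@@]1(C=O)C2=CCCC(C)(C)[C@@H]2CC[C@H]1C)CCO[Si](C)(C)C(C)(C)C | intermediate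
20 | hydrazone of 19 | C[C@H](CC[C@@]1(C=NN)C2=CCCC(C)(C)[C@@H]2CC[C@H]1C)CCO[Si](C)(C)C(C)(C)C | intermediate
21 | (3R)-3-methyl-5-[(1R,2R,4aS)-1,2,5,5-tetramethyl-1,2,3,4,4a,5,6,7-octahydronaphthalen-1-yl]pentan-1-ol | C[C@H](CC[C@@]1(C)C2=CCCC(C)(C)[C@@H]2CC[C@H]1C)CCO | intermediate
22 | (3R)-3-methyl-5-[(1R,2R,4aS)-1,2,5,5-tetramethyl-1,2,3,4,4a,5,6,7-octahydronaphthalen-1-yl]pentanal | C[C@H](CC[C@@]1(C)C2=CCCC(C)(C)[C@@H]2CC[C@H]1C)CC=O | intermediate
23 | (3R)-3-methyl-5-[(1R,2R,4aS)-1,2,5,5-tetramethyl-1,2,3,4,4a,5,6,7-octahydronaphthalen-1-yl]pentanoic acid | C[C@H](CC[C@@]1(C)C2=CCCC(C)(C)[C@@H]2CC[C@H]1C)CC(=O)O | intermediate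
24 | cis-2-phenyl-1,3-dioxan-5-ol (1,3-O-benzylidene-glycerol) | O[C@H]1CO[C@@H](c2ccccc2)OC1 | starting material
25 | cis-2-phenyl-1,3-dioxan-5-yl ester of 23 | C[C@H](CC[C@@]1(C)C2=CCCC(C)(C)[C@@H]2CC[C@H]1C)CC(=O)O[C@H]3CO[C@@H](c4ccccc4)OC3 | intermediate
26 | 2-hydroxy-1,3,2-dioxaborinan-5-yl ester of 23 (cyclic borate) | C[C@H](CC[C@@]1(C)C2=CCCC(C)(C)[C@@H]2CC[C@H]1C)CC(=O)OC3COB(O)OC3 | intermediate
27 | 1,3-dihydroxypropan-2-yl (3R)-3-methyl-5-[(1R,2R,4aS)-1,2,5,5-tetramethyl-1,2,3,4,4a,5,6,7-octahydronaphthalen-1-yl]pentanoate | C[C@H](CC[C@@]1(C)C2=CCCC(C)(C)[C@@H]2CC[C@H]1C)CC(=O)OC(CO)CO | target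

**Step count and risks**
Total steps: 18. Longest linear sequence: 15 (steps 1–3 then 7–18; equally steps 4–6 then 7–18).

Steps most likely to fail:

1. Step 11. The (Z)-propenyl terminus disfavours the s-cis diene and the α-alkylated ester is only a moderate dienophile, so the cycloaddition may be sluggish, may lose endo preference, or may leak Z to E through a stepwise zwitterionic course. The fallback sets out from 15 and comes back to the route at 19. Reduction of 15 with iBu2AlH (CH2Cl2, −78 °C) should give the allenyl carbinol F1, and MnO2 (CH2Cl2) should oxidise it to the 2,3-allenal F2, whose formyl group is a much stronger and more endo-directing activator. Me2AlCl at −78 °C should then give the bicyclic dienal F3, and diimide (KO2CN=NCO2K, AcOH, MeOH) should saturate C6=C7 to give 19, so that steps 12–14 are replaced.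

2. Step 10. The allene axis may erode through equilibration of the allenylpalladium intermediate or of the product by zerovalent palladium, or the allenoate may isomerise to a conjugated dienoate. The fallback sets out from 14 and comes back to the route at 19. Copper-mediated anti SN2′ substitution of 14 with (iPrO)Me2SiCH2MgCl and CuBr·SMe2 (THF, −78 °C) should give the allenylmethylsilane F4 with the same sense of chirality transfer. Tamao oxidation (H2O2, KF, KHCO3, THF/MeOH) should convert it into the allenyl carbinol F1, which is carried on through the allenal F2 and the bicyclic dienal F3 to 19 as described above.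

3. Step 18. The acyl group may shift from the secondary to a primary oxygen during or after acetal removal, or the transacetalisation may stall. The fallback sets out from 23 and comes back to the route at 27. Glycerol is silylated at both primary hydroxyls (TBSCl, imidazole, DMF) to give 1,3-bis[(tert-butyldimethylsilyl)oxy]propan-2-ol F5. Steglich coupling with 23 (EDC·HCl, DMAP) should give the bis-silyl ester F6, and buffered HF·pyridine (pyridine, THF, 0 °C) should release 27.

**Further compounds**
F1 | step 11 | (Ra,8E,10Z)-2-[(3R)-5-[(tert-butyldimethylsilyl)oxy]-3-methylpentyl]-7,7-dimethyldodeca-2,3,8,10-tetraen-1-ol | OCC(CC[C@@H](C)CCO[Si](C)(C)C(C)(C)C)=[C@]=C([H])CCC(C)(C)/C=C/C=C\C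
F2 | step 11 | (Ra,8E,10Z)-2-[(3R)-5-[(tert-butyldimethylsilyl)oxy]-3-methylpentyl]-7,7-dimethyldodeca-2,3,8,10-tetraenal | O=CC(CC[C@@H](C)CCO[Si](C)(C)C(C)(C)C)=[C@]=C([H])CCC(C)(C)/C=C/C=C\C
F3 | step 11 | (1S,2R,4aS)-1-[(3R)-5-[(tert-butyldimethylsilyl)oxy]-3-methylpentyl]-2,5,5-trimethyl-1,2,4a,5,6,7-hexahydronaphthalene-1-carbaldehyde | C[C@H](CC[C@@]1(C=O)C2=CCCC(C)(C)[C@@H]2C=C[C@H]1C)CCO[Si](C)(C)C(C)(C)C
F4 | step 10 | [(Ra,8E,10Z)-2-[(3R)-5-[(tert-butyldimethylsilyl)oxy]-3-methylpentyl]-7,7-dimethyldodeca-2,3,8,10-tetraen-1-yl](isopropoxy)dimethylsilane | CC(C)O[Si](C)(C)CC(CC[C@@H](C)CCO[Si](C)(C)C(C)(C)C)=[C@]=C([H])CCC(C)(C)/C=C/C=C\C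
F5 | step 18 | 1,3-bis[(tert-butyldimethylsilyl)oxy]propan-2-ol | CC(C)(C)[Si](C)(C)OCC(O)CO[Si](C)(C)C(C)(C)C
F6 | step 18 | 1,3-bis[(tert-butyldimethylsilyl)oxy]propan-2-yl ester of 23 | C[C@H](CC[C@@]1(C)C2=CCCC(C)(C)[C@@H]2CC[C@H]1C)CC(=O)OC(CO[Si](C)(C)C(C)(C)C)CO[Si](C)(C)C(C)(C)C
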